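Count the living ends.

    free monomer + initiator → living end + monomer in chains (k1 = 2.3 M⁻¹ s⁻¹)
    free monomer + living end → monomer in chains + living end, rate k2*[living end]*[free monomer] (k2 = 1.6 M⁻¹ s⁻¹)
    initiator + impurity → spent initiator (k3 = 200 M⁻¹ s⁻¹)

the same everywhere: initiator 8.6 mM; impurity 1.9 mM
- violet: free monomer 0.20 M (fed, over 0.500 min); time 1.0 min; a stirred flask in which free monomer is dosed at a steady rate over 0.500 min without added volume, worked up at 1.0 min
- teal: free monomer 0.20 M; time 1.0 min; a closed flask charged with all of it at once and left for 1.0 min
- red: free monomer 0.20 M; a single well-mixed tank run continuously and read at steady state, 1.0 min in it on average

- the stated concentrations are those of everything mixed, before any reaction; amounts are the same in each set-up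
- the feed brings no volume worth counting
- run time (violet): 1.0 min

- the set-up with the highest amount of monomer in chains at the outlet or at the end, in percent of the free monomer put in ("none" if the first two lie within 2 percentage points) (violet / teal / red / none)
- amount of monomer in chains at the outlet or at the end, in percent of the free monomer put in, violet
- amount of monomer in chains at the outlet or at the end, in percent of the free monomer put in, teal
- amount of monomer in chains at the outlet or at the end, in percent of the free monomer put in, red

The bench rule of thumb is a titration: you take impurity off initiator one for one, call the remainder the living ends, L = 6.70 mM, and let free monomer fall pseudo-first-order with the constant k of the second step, 1.6 M⁻¹ s⁻¹. On a logarithmic scale that fall is a straight line, so you can carry one number, D, the powers of ten of free monomer lost in a time t, which is k·L·t divided by the natural logarithm of ten. For teal, with 1.0 min, k·L·t is 0.643, and so D = 0.279.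

The border of the rule is a race at the start of teal, where the initiator charge removes impurity at 1.72 s⁻¹ while the free monomer charge removes initiator at 0.460 s⁻¹. The rule stops where these come level, and their ratio of 3.74 puts teal on the titration's side.

My own reckoning therefore gives teal 47.4%. In violet, dosed free monomer stays 45.0 s on average, which scales D down and gives 38.3%. In the red tank the straight line gives way to a mixed balance, and if L is the same there, the answer is 39.1%. I commit to teal.

The forecast also says teal, with 38.6% for violet, 48.6% for teal and 40.9% for red, each above mine. It starts from this: “Impurity destroys initiator quickly, so about 1.8–1.9 mM is lost and about 6.7 mM of living ends form.”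

The simulation gives teal as best, with 38.6% for violet, 48.6% for teal and 40.9% for red. To move violet by 5 points, initiator has to stand at 7.52 mM or 9.78 mM.

Teal leaves 51.4% of its free monomer, which is 0.289 powers of ten against D. Two things acting together hold teal there, the step that turns initiator into spent initiator and the reading at 1.0 min and not ten times later. With that step struck out, teal goes from 48.6% to 56.8%, and the rule, with L now at the initiator charge, puts D at 0.359 and the answer at 56.2%. With that step kept and the reading moved from 1.0 min to 10.0 min, teal goes from 48.6% to 99.9%, while D grows to 2.79, which gives 99.8%.

(The numbers of this flask were set for the occasion; what happens was integrated by code.)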